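The earlier runs and the new flask were computed for substances that don't exist, and the scatter is random.

We follow a leftover: H, the solid substrate lost but not yet seen as target, in percent of the charge.

| setting | violet | teal | flask |
|---|---|---|---|
| solid substrate | 0.50 M | 0.50 M | 0.50 M |
| partner | 0.37 M | 0.83 M | 0.550 M |
| second substrate | 0.50 M | 0.50 M | 0.500 M |
| catalyst | 5 mM | 5 mM | 5.0 mM |
| remark | run made earlier | run made earlier |  |
| time |  |  | 3.0 min |

| run | time / s | target / % | solid substrate / % |
|---|---|---|---|
| violet | 10.0 | 2 | 93 |
| violet | 15.0 | 0 | 94 |
| violet | 30.0 | 1 | 89 |
| violet | 60.0 | 9 | 75 |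
| violet | 120 | 19 | 58 |
| teal | 10.0 | 0 | 94 |
| teal | 25.0 | 1 | 90 |
| teal | 50.0 | 9 | 79 |
| teal | 80.0 | 18 | 69 |
| teal | 120 | 32 | 55 |

(standard deviation of a reading: 1.5 percentage points)

- the target standing at 3.0 min, as a percentage of the solid substrate charged
- the change that raises the amount of target at 3.0 min, in percent of the solid substrate charged most ("none" if none brings more than 2 percentage points) (Friday's / Thursday's / Tuesday's / Sunday's / none)
- amount of target at 3.0 min, in percent of the solid substrate charged, after Friday's

- Friday's: doubling the amount of partner, all else as stated
- Thursday's: doubling the dissolution coefficient of the solid substrate, all else as stated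
- Tuesday's: doubling the solubility of the solid substrate, all else as stated
- Sunday's: doubling the amount of catalyst, all else as stated

- solid substrate is a solid; its amount is given per volume of the solution
- at the start none of the solid substrate is in solution

By 120 s the solid has lost 42.0% in violet and 45.0% in teal, with twice the partner. So we take the feed f into solution as steady and independent of partner, and extrapolate the mean loss to S = 65.2% by 3.0 min.

Two times remain, the run time t and the holding time τ, which is H over the rate of target rise, the induction period of target. The last readings give 138 s in violet and 37.1 s in teal, each carrying the scatter of 1.5 percentage points. Taking τ inversely proportional to partner and averaging both runs, our flask has 74.4 s, the time dissolved material waits for partner.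

Integrating the balance of H from none gives the target P:

dH/dt = f − H/τ

P = S·(1 − (τ/t)(1 − exp(−t/τ)))

With t/τ = 2.42, the share of S that is target is 62.3%, so we expect 40.7%.

The forecast gave 39%, less than ours, with 52% after Friday's, and chose Sunday's: “Doubling catalyst speeds the feed”.

The flask gives 37.5%, and 55.6% after Friday's.

starting material + partner + catalyst → catalyst + target (k = 9.30 M⁻² s⁻¹); second substrate + partner + catalyst → catalyst + second product (k = 1.70 M⁻² s⁻¹); solid substrate ⇌ starting material, rate k3*(cs3 - [starting material]) while solid is left; crystals form when [starting material] > cs3 (solubility = 0.320 M, k = 0.00710 s⁻¹) Tuesday's brings 22 points, more than the 4.5 points of Sunday's. This flask's solid lost by 3.00 min is 62.0%, and our share of it makes 38.6%. In the neighbour flask with 0.22 M of partner, τ becomes 186 s, and its solid lost, 53.9%, makes 19.4%; that flask holds 18.0%.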